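**Plan**

- Retrosynthesis, in order: the dihydrofuran ring is opened at O1–C2 and C3–C3a (benzofuran numbering), giving myrcene and a bromo acetylphloroglucinol; then C–Br, the aryl–acetyl bond and three O–benzyl bonds are cut; then the pyranone at C4'–C5' and O1'–C2' (primed atoms, counted from the ring oxygen); last the bridge-carbon–malonate bond.
- Enabling feature: C2', C3' and C4' of the pyranone, with the bridge CH2 on C3', are a C-benzylated malonyl unit, and C5', C6' and O1' with their methyl and ethyl groups are pentan-3-one. The CH2 joining arene C7 to pyranone C3' can therefore sit on the malonyl carbon before the heterocycle exists, so no symmetric bis-arene or bis-pyranone methane can arise.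
- Forward: the benzene ring is bought, its formyl carbon becomes the bridge and is extended to an arylmethylmalonyl dichloride; the pyranone ring closes in step 7; debenzylation, C-acetylation and bromination follow; the dihydrofuran ring closes last.
- Stereochemistry: the only stereocentre, C2 (R), is set in step 11 by the chiral phosphine on palladium in the C–O bond-forming allylic substitution; no later step can erode it.

Key step: step 7

Assumption: the sense of induction of the sulfinamide phosphine ligand in step 11 is taken from the annulation of simple 2-bromophenols with 2-substituted butadienes, and the antipode that gives the (R)-2-alkenyl-2,3-dihydrobenzofuran there is the one used.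

**Route**

Step 1
Reactants: 1 2,4,6-trihydroxybenzaldehyde
Product: 2 2,4,6-tris(benzyloxy)benzaldehyde
Conditions: BnBr (3.6 equiv), K2CO3, DMF, 60 °C
Reagents that add atoms: benzyl bromide, BrCc1ccccc1
Why: Williamson O-alkylation of the phenoxides, in which the formyl group lowers ring nucleophilicity enough that oxygen rather than ring carbon is benzylated, and excess bromide with heating overcomes the two hydroxyls chelated to the aldehyde.

Step 2
Reactants: 2 2,4,6-tris(benzyloxy)benzaldehyde; 3 dimethyl malonate
Product: 4 dimethyl 2-{[2,4,6-tris(benzyloxy)phenyl]methylidene}malonate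
Conditions: piperidine (cat.), AcOH (cat.), toluene, reflux, Dean–Stark
Reagents that add atoms: none
Why: Knoevenagel condensation through the piperidine-derived iminium ion, driven to completion by azeotropic removal of water although the aldehyde is electron-rich and flanked by two benzyloxy groups.

Step 3
Reactants: 4 dimethyl 2-{[2,4,6-tris(benzyloxy)phenyl]methylidene}malonate
Product: 5 dimethyl 2-[2,4,6-tris(benzyloxy)benzyl]malonate
Conditions: NaBH4, THF/MeOH, 0 °C
Reagents that add atoms: none
Why: conjugate hydride reduction of an alkylidene malonate by NaBH4, which should be fast at 0 °C while esters and benzyl ethers stay intact, and no stereocentre results because the malonate carbon carries two identical esters.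

Step 4
Reactants: 5 dimethyl 2-[2,4,6-tris(benzyloxy)benzyl]malonate
Product: 6 2-[2,4,6-tris(benzyloxy)benzyl]malonic acid
Conditions: KOH, THF/MeOH/H2O, 50 °C; then 1 M HCl, 0 °C
Reagents that add atoms: potassium hydroxide, [K+].[OH-]
Why: saponification of both methyl esters and cold acidification should give the monosubstituted malonic acid, which decarboxylates only on heating and is therefore isolated below room temperature.

Step 5
Reactants: 7 pentan-3-one
Product: 8 (Z)-trimethyl(pent-2-en-3-yloxy)silane (Z isomer expected to predominate; the geometry is lost in step 7)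
Conditions: Me3SiCl, NaI, Et3N, MeCN, rt; pentane extraction, distillation
Reagents that add atoms: chlorotrimethylsilane, C[Si](C)(C)Cl
Why: silyl enol ether formation by soft enolisation with Me3SiI made in the flask and Et3N, and since the ketone is symmetric only one constitutional enol ether can form.

Step 6
Reactants: 6 2-[2,4,6-tris(benzyloxy)benzyl]malonic acid
Product: 9 2-[2,4,6-tris(benzyloxy)benzyl]malonyl dichloride
Conditions: 1-chloro-N,N,2-trimethylprop-1-en-1-amine (2.2 equiv), CH2Cl2, 0 °C to rt; volatiles and amide removed at 0.1 mbar; used crude at once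
Reagents that add atoms: 1-chloro-N,N,2-trimethylprop-1-en-1-amine (Ghosez reagent), CC(C)=C(Cl)N(C)C
Why: acid chloride formation with the neutral α-chloroenamine releases only an amide, so no HCl, Vilsmeier species or oxalyl chloride is present that could formylate or acylate the electron-rich tris(benzyloxy)arene.

Step 7
Reactants: 9 2-[2,4,6-tris(benzyloxy)benzyl]malonyl dichloride; 8 (Z)-trimethyl(pent-2-en-3-yloxy)silane
Product: 11 6-ethyl-4-hydroxy-5-methyl-3-[2,4,6-tris(benzyloxy)benzyl]pyran-2-one, via keto acid chloride 10 (not isolated)
Conditions: 8 (1.3 equiv), Et2O, −78 °C to rt; extraction into aq NaHCO3, then acidification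
Reagents that add atoms: none
Why: The enol ether carbon of 8 attacks one acyl chloride of 9 (directly, or after loss of HCl through the chlorocarbonyl ketene) to form the C4'–C5' bond and keto acid chloride 10 with loss of Me3SiCl; the ethyl ketone of 10 then enolises towards the doubly activated C–H and its enol oxygen closes on the second acyl chloride to form O1'–C2', and tautomerisation gives the 4-hydroxy-2-pyranone. The closest known reaction type is the acylation of ketone trimethylsilyl enol ethers with malonyl dichloride and its monosubstituted congeners, which gives 4-hydroxy-2-pyranones directly. The single new ring closes by a 6-exo-trig lactonisation of the enol oxygen onto the acyl chloride carbonyl. No stereocentre is created, because both sp3 centres of 10 end as sp2 carbons of the pyranone. The step needs acylation of the enol ether at carbon before oxygen and one enol ether per dichloride: without a Lewis base the silyl enol ether reacts at carbon, the second acylation is intramolecular and so outruns a second intermolecular one, and the symmetric ketone offers only one enol ether. The arene cannot cyclise onto its own side chain because both ortho positions carry benzyloxy groups, and at −78 °C its two free positions should be far poorer nucleophiles than the enol ether.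

Step 8
Reactants: 11 6-ethyl-4-hydroxy-5-methyl-3-[2,4,6-tris(benzyloxy)benzyl]pyran-2-one
Product: 12 6-ethyl-4-hydroxy-5-methyl-3-(2,4,6-trihydroxybenzyl)pyran-2-one
Conditions: H2 (1 atm), Pd/C (10 wt%), EtOAc/MeOH, rt; stopped after uptake of 3 equiv
Reagents that add atoms: none
Why: catalytic hydrogenolysis of the three aryl benzyl ethers, with the tetrasubstituted vinylogous-ester C5'=C6' bond of the pyranone expected to resist hydrogenation at atmospheric pressure.

Step 9
Reactants: 12 6-ethyl-4-hydroxy-5-methyl-3-(2,4,6-trihydroxybenzyl)pyran-2-one
Product: 13 3-(3-acetyl-2,4,6-trihydroxybenzyl)-6-ethyl-4-hydroxy-5-methylpyran-2-one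
Conditions: Ac2O (1.1 equiv), BF3·OEt2 (3 equiv), EtOAc, 0 °C to rt; then H2O/MeOH, 50 °C
Reagents that add atoms: acetic anhydride, CC(=O)OC(C)=O
Why: Friedel–Crafts C-acetylation of a C-alkylphloroglucinol, where the two free ring positions of 12 are equivalent by the mirror plane through the bridge carbon so one isomer should form, the new acetyl group deactivates the ring against a second acylation, and the aqueous methanolic work-up frees the product from boron and cleaves any O-acetate.

Step 10
Reactants: 13 3-(3-acetyl-2,4,6-trihydroxybenzyl)-6-ethyl-4-hydroxy-5-methylpyran-2-one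
Product: 14 3-(3-acetyl-5-bromo-2,4,6-trihydroxybenzyl)-6-ethyl-4-hydroxy-5-methylpyran-2-one
Conditions: NBS (1.0 equiv), MeCN, −20 °C
Reagents that add atoms: N-bromosuccinimide, O=C1CCC(=O)N1Br
Why: electrophilic aromatic bromination at the only remaining ring C–H, which lies between two hydroxyls and is the most nucleophilic carbon of the molecule, with one equivalent of reagent at low temperature to spare pyranone C3' and the bridge-bearing carbon.

Step 11
Reactants: 14 3-(3-acetyl-5-bromo-2,4,6-trihydroxybenzyl)-6-ethyl-4-hydroxy-5-methylpyran-2-one; 15 myrcene (7-methyl-3-methyleneocta-1,6-diene, 3 equiv)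
Product: 16 3-{[(2R)-5-acetyl-4,6-dihydroxy-2-(6-methylhepta-1,5-dien-2-yl)-2,3-dihydro-1-benzofuran-7-yl]methyl}-6-ethyl-4-hydroxy-5-methylpyran-2-one
Conditions: Pd2(dba)3·CHCl3 (5 mol%), tert-butanesulfinamide-derived chiral monophosphine of the TY-Phos type (12 mol%, antipode as assumed above), NaOPh (3 equiv), 1,4-dioxane, 70 °C
Reagents that add atoms: none
Why: enantioselective Heck/Tsuji–Trost heteroannulation of an o-bromophenol with a 1,3-diene, in which zerovalent palladium inserts into C–Br, the aryl group adds to the terminal CH2 of the monosubstituted vinyl group of myrcene, and the resulting π-allyl complex is closed 5-exo at its internal terminus by the phenoxide para to the acetyl group (the most acidic phenol and the only one not chelated to the ketone), the (R) configuration at C2 being fixed in this C–O bond formation by the chiral ligand after π–σ–π equilibration of the allyl.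

**Compound list**

1 | 2,4,6-trihydroxybenzaldehyde | O=Cc1c(O)cc(O)cc1O | starting material
2 | 2,4,6-tris(benzyloxy)benzaldehyde | O=Cc1c(OCc2ccccc2)cc(OCc2ccccc2)cc1OCc1ccccc1 | intermediate
3 | dimethyl malonate | COC(=O)CC(=O)OC | starting material
4 | dimethyl 2-{[2,4,6-tris(benzyloxy)phenyl]methylidene}malonate | COC(=O)C(=Cc1c(OCc2ccccc2)cc(OCc2ccccc2)cc1OCc1ccccc1)C(=O)OC | intermediate
5 | dimethyl 2-[2,4,6-tris(benzyloxy)benzyl]malonate | COC(=O)C(Cc1c(OCc2ccccc2)cc(OCc2ccccc2)cc1OCc1ccccc1)C(=O)OC | intermediate
6 | 2-[2,4,6-tris(benzyloxy)benzyl]malonic acid | OC(=O)C(Cc1c(OCc2ccccc2)cc(OCc2ccccc2)cc1OCc1ccccc1)C(O)=O | intermediate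
7 | pentan-3-one | CCC(=O)CC | starting material
8 | (Z)-trimethyl(pent-2-en-3-yloxy)silane | C/C=C(/CC)O[Si](C)(C)C | intermediate
9 | 2-[2,4,6-tris(benzyloxy)benzyl]malonyl dichloride | ClC(=O)C(Cc1c(OCc2ccccc2)cc(OCc2ccccc2)cc1OCc1ccccc1)C(Cl)=O | intermediate
10 | 4-methyl-3,5-dioxo-2-[2,4,6-tris(benzyloxy)benzyl]heptanoyl chloride (diastereomer and tautomer mixture, not isolated) | CCC(=O)C(C)C(=O)C(Cc1c(OCc2ccccc2)cc(OCc2ccccc2)cc1OCc1ccccc1)C(Cl)=O | intermediate
11 | 6-ethyl-4-hydroxy-5-methyl-3-[2,4,6-tris(benzyloxy)benzyl]pyran-2-one | CCc1oc(=O)c(Cc2c(OCc3ccccc3)cc(OCc3ccccc3)cc2OCc2ccccc2)c(O)c1C | intermediate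
12 | 6-ethyl-4-hydroxy-5-methyl-3-(2,4,6-trihydroxybenzyl)pyran-2-one | CCc1oc(=O)c(Cc2c(O)cc(O)cc2O)c(O)c1C | intermediate
13 | 3-(3-acetyl-2,4,6-trihydroxybenzyl)-6-ethyl-4-hydroxy-5-methylpyran-2-one | CCc1oc(=O)c(Cc2c(O)cc(O)c(C(C)=O)c2O)c(O)c1C | intermediate
14 | 3-(3-acetyl-5-bromo-2,4,6-trihydroxybenzyl)-6-ethyl-4-hydroxy-5-methylpyran-2-one | CCc1oc(=O)c(Cc2c(O)c(Br)c(O)c(C(C)=O)c2O)c(O)c1C | intermediate
15 | myrcene (7-methyl-3-methyleneocta-1,6-diene) | C=CC(=C)CCC=C(C)C | starting material
16 | 3-{[(2R)-5-acetyl-4,6-dihydroxy-2-(6-methylhepta-1,5-dien-2-yl)-2,3-dihydro-1-benzofuran-7-yl]methyl}-6-ethyl-4-hydroxy-5-methylpyran-2-one | C=C(CCC=C(C)C)[C@H]1Cc2c(O)c(C(C)=O)c(O)c(Cc3c(O)c(C)c(CC)oc3=O)c2O1 | target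

**Count**

Total step count: 11. Longest linear sequence: 10 steps (steps 1–4 and 6–11, from 1 to 16).

**Steps most likely to fail**

Step 11.
- What may go wrong: oxidative addition may stall on the di-ortho-oxygenated bromide, which enters the cycle as a polyphenoxide. Ring closure may partly run through the hydroxyl beside the acetyl group. Enantiocontrol may be lost because the para-acyl phenoxide is a good leaving group and the allylic ether can reionise. The base may promote exchange of the two halves across the methylene bridge, and β-hydride elimination may give an open aryl triene.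
- Fallback, from 13 back to 16: 13 is iodinated with N-iodosuccinimide (MeCN, −20 °C) to 3-(3-acetyl-2,4,6-trihydroxy-5-iodobenzyl)-6-ethyl-4-hydroxy-5-methylpyran-2-one F1. The more reactive iodide is annulated with 15 under ligand-free Larock conditions (Pd(OAc)2, n-Bu4NCl, NaHCO3, DMF, 80 °C); the weak bicarbonate base should leave the chelated hydroxyls protonated and give racemic 16 F2. The enantiomers are then separated by preparative chromatography on a chiral stationary phase to give 16.

Step 7 (together with the handling of 9 from step 6).
- What may go wrong: the dichloride may be consumed before it meets the enol ether, by attack of an ortho benzyloxy oxygen on the acyl chloride with loss of benzyl chloride, by dimerisation of the derived ketene, or by acylation of the electron-rich arene. Acylation of the enol ether at oxygen would stop at enol esters.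
- Fallback, from 2 and 8 back to 11: the parent reaction, 8 with malonyl dichloride (Et2O, −78 °C to rt), should give 6-ethyl-4-hydroxy-5-methylpyran-2-one F3. F3 is joined to aldehyde 2 by three-component reductive alkylation (Hantzsch ester, L-proline cat., CH2Cl2, rt): Knoevenagel condensation forms 6-ethyl-5-methyl-3-{[2,4,6-tris(benzyloxy)phenyl]methylidene}pyran-2,4-dione F4, which is reduced in the flask by hydride transfer to 11. The bridge carbon still comes from the arene aldehyde and the alkylidene is reduced as it forms, so the union stays unsymmetrical. This bypasses steps 2–4 and 6.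

Step 9.
- What may go wrong: acylation may continue to the diacetyl compound at the last free ring position, or stop at O-acetates that do not rearrange to the C-acetyl product.
- Fallback, from 12 back to 13: Houben–Hoesch acylation with acetonitrile (ZnCl2, HCl gas, Et2O, 0 °C) should precipitate 1-{3-[(6-ethyl-4-hydroxy-5-methyl-2-oxopyran-3-yl)methyl]-2,4,6-trihydroxyphenyl}ethaniminium chloride F5. Its positive charge blocks a second acylation and a nitrile cannot acylate oxygen. Hydrolysis in water at 80 °C then gives 13.

**Further compounds**

F1 | step 11 | 3-(3-acetyl-2,4,6-trihydroxy-5-iodobenzyl)-6-ethyl-4-hydroxy-5-methylpyran-2-one | CCc1oc(=O)c(Cc2c(O)c(I)c(O)c(C(C)=O)c2O)c(O)c1C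
F2 | step 11 | racemic 3-{[5-acetyl-4,6-dihydroxy-2-(6-methylhepta-1,5-dien-2-yl)-2,3-dihydro-1-benzofuran-7-yl]methyl}-6-ethyl-4-hydroxy-5-methylpyran-2-one | C=C(CCC=C(C)C)C1Cc2c(O)c(C(C)=O)c(O)c(Cc3c(O)c(C)c(CC)oc3=O)c2O1
F3 | step 7 | 6-ethyl-4-hydroxy-5-methylpyran-2-one | CCc1oc(=O)cc(O)c1C
F4 | step 7 | 6-ethyl-5-methyl-3-{[2,4,6-tris(benzyloxy)phenyl]methylidene}pyran-2,4-dione | CCC1=C(C)C(=O)C(=Cc2c(OCc3ccccc3)cc(OCc3ccccc3)cc2OCc2ccccc2)C(=O)O1
F5 | step 9 | 1-{3-[(6-ethyl-4-hydroxy-5-methyl-2-oxopyran-3-yl)methyl]-2,4,6-trihydroxyphenyl}ethaniminium chloride | CCc1oc(=O)c(Cc2c(O)cc(O)c(C(C)=[NH2+])c2O)c(O)c1C.[Cl-]
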